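Left-handed product forms from the left-handed substrate, which is half of the substrates charged, so in the flask its curve has 50.0% of the charge as ceiling.

| setting | blue | ochre | flask |
|---|---|---|---|
| left-handed substrate | 0.10 M | 0.10 M | 0.10 M |
| right-handed substrate | 0.10 M | 0.10 M | 0.10 M |
| solid reagent | 1.5 equiv | 1.5 equiv | 1.50 equiv |
| catalyst | 2.5 mol% | 10 mol% | 5 mol% |
| remark | run made earlier | run made earlier |  |
| time |  |  | 6.0 min |

| run | time / min | left-handed product / % |
|---|---|---|
| blue | 0.500 | 1.8 |
| blue | 1.33 | 3.5 |
| blue | 2.50 | 5.9 |
| blue | 4.00 | 10.2 |
| blue | 6.00 | 17.2 |
| blue | 8.00 | 21.1 |
| ochre | 1.33 | 10.5 |
| ochre | 2.50 | 18.8 |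
| ochre | 4.00 | 28.7 |
| ochre | 5.00 | 32.5 |
| ochre | 6.00 | 33.8 |
| ochre | 8.00 | 40.0 |

(readings scatter by 1 percentage point)

- catalyst is single-handed; left-handed substrate and right-handed substrate are mirror images of each other, charged as a racemate, each of them at the stated concentration
- given per volume of solution although it is solid: solid reagent
- what was read earlier has a scatter of 1 percentage point, one standard deviation
- steps thought possible: partner + catalyst + left-handed substrate -> catalyst + left-handed product; partner + catalyst + right-handed substrate -> catalyst + right-handed product; solid reagent <-> partner
- at the start none of the solid reagent is in solution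

- how much left-handed product there is at 6.0 min, in percent of the left-handed substrate and right-handed substrate together charged
- the change that raises the amount of left-handed product at 6.0 min, in percent of the left-handed substrate and right-handed substrate together charged most ("none" if none brings more than 2 percentage points) (beta / zeta / gamma / none)
- amount of left-handed product at 6.0 min, in percent of the left-handed substrate and right-handed substrate together charged, after beta

- beta: doubling the dissolution coefficient of the solid reagent, all else as stated
- zeta: doubling the solubility of the solid reagent, all else as stated
- gamma: doubling the amount of catalyst, all else as stated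

Up to 1.33 min, the blue run climbs at 0.0263 min⁻¹ and the ochre run at 0.0789 min⁻¹, as fractions of the charge, so I start the flask at their geometric mean, 0.0456 min⁻¹. Catalyst and partner meet each molecule of left-handed substrate alike, so that substrate decays in a pseudo-first-order way, and its exposure is minus the logarithm of the fraction of it left. Exposure at a fixed time is taken as a power of the catalyst loading, and this catalyst exponent is read from the two runs, with their scatter:

blue, at 6.00 min: 0.422

ochre, at 6.00 min: 1.13

catalyst exponent: 0.709

flask, at 6.0 min: exposure 0.689, left-handed product 24.9%

That is less than the 27.4% of a straight line from the start, so my flask curve bends slightly. Gamma turns the flask into the ochre recipe, whose reading of 33.8% is a gain of 8.9 percentage points against a bar of 2 points. The two runs differ in catalyst loading, so they give me no reckoning for beta or zeta, and I choose gamma as the change with a gain read from a run, without a figure of my own to hold against it.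

The forecast gives 25%, 29% after beta, and, unlike my choice, zeta, holding that “Doubling solubility doubles dissolved partner throughout”.

The flask gives 26.9%, 28.2% after beta, and an exposure of 0.773.

    partner + catalyst + left-handed substrate → catalyst + left-handed product (k = 360 M⁻² min⁻¹)
    partner + catalyst + right-handed substrate → catalyst + right-handed product (k = 150 M⁻² min⁻¹)
    solid reagent ⇌ partner, rate k3*(cs3 - [partner]) while solid is left; crystals form when [partner] > cs3 (solubility = 0.0890 M, k = 1.70 min⁻¹)

Gamma gains 8.6 points, more than zeta's 3.2 points or beta's 1.3 points, and at 6.00 min the flask holds 0% of its solid reagent. Carrying the catalyst exponent from the flask's exposure to the neighbouring flask with 12 mol% of catalyst gives an exposure of 1.44 and a reckoned 38.1% of left-handed product, and that neighbouring flask gives 37.3%.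

(The numbers in the tables were computed for substances that don't exist, and the scatter is random.)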